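The six-membered carbocycle carries the spirolactone C–O bond and the fused-lactone α-C–H on its two allylic carbons, 1,4 across the ring C=C, the spiro oxygen lying on the face that bears the cis-fused cyclopentane and γ-lactone; the ring is therefore a reductively opened 7-oxanorbornene. Everything rests on an intramolecular furan Diels–Alder reaction through the future lactone ester: furan C2 and C5 add to the cyclopentene C=C, closing the carbocycle and the fused γ-lactone and setting four stereocentres in one operation. The precursor is a 4,5-dialkyl-2-furoate, both side-chain stereocentres in place, esterified to the secondary hydroxyl of (1S,4R)-1-methylcyclopent-2-ene-1,4-diol. SmI2 then cuts the oxygen bridge and the freed alkoxide closes the spirolactone.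

Key step: step 11

Remark: the chiral ligand antipodes in steps 3 and 6 are those expected to give the configurations drawn ((R)-BINAP in step 6 follows the usual facial model for (E)-enoates) and would be confirmed on a first small run; cycloadduct 20 is assumed to revert on warming and is therefore handled cold.

Step 1
Reactants: 1 4,5-dibromofuran-2-carboxylic acid
Product: 2 tert-butyl 4,5-dibromofuran-2-carboxylate
Conditions: Cl3CC(=NH)OtBu, BF3·OEt2 (cat.), CH2Cl2–cyclohexane, 25 °C
Reagents that add atoms: tert-butyl 2,2,2-trichloroacetimidate, CC(C)(C)OC(=N)C(Cl)(Cl)Cl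
Why: Acid-catalysed O-alkylation of the carboxylic acid by the imidate (tert-butyl cation transfer) should give the tert-butyl ester, which later lets the furoate be unmasked beside two methyl esters.

Step 2
Reactants: 2 tert-butyl 4,5-dibromofuran-2-carboxylate
Product: 5 tert-butyl 4-bromo-5-formylfuran-2-carboxylate, via furylmagnesium chloride 3 (not isolated), via magnesium hemiaminalate 4 (not isolated)
Conditions: iPrMgCl·LiCl, THF, −40 °C; DMF, −40 → 0 °C; aq. NH4Cl
Reagents that add atoms: N,N-dimethylformamide, CN(C)C=O
Why: Bromine–magnesium exchange should occur only at C5, the position next to the ring oxygen whose carbanion is best stabilised, at a temperature where the tert-butyl ester is inert, and the furyl Grignard reagent is then formylated by DMF (Bouveault formylation).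

Step 3
Reactants: 5 tert-butyl 4-bromo-5-formylfuran-2-carboxylate; 6 1-methoxy-1-(trimethylsilyloxy)ethene
Product: 8 tert-butyl 4-bromo-5-[(1S)-1-hydroxy-3-methoxy-3-oxopropyl]furan-2-carboxylate, via trimethylsilyl ether 7 (not isolated)
Conditions: Ti(OiPr)4 (5 mol %), tridentate Schiff-base ligand from 2-amino-2'-hydroxy-1,1'-binaphthyl and 3-bromo-5-tert-butylsalicylaldehyde (antipode giving the S carbinol), 3,5-di-tert-butylsalicylic acid (5 mol %), Et2O, −10 °C; then 1 M HCl, THF, 0 °C
Reagents that add atoms: none
Why: Catalytic enantioselective Mukaiyama acetate aldol reaction, in which the chiral titanium Schiff-base complex activates the aldehyde and shields one of its faces, so the carbinol centre is set by the catalyst, and the silyl-transfer product is cleaved by the acidic work-up.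

Step 4
Reactants: 8 tert-butyl 4-bromo-5-[(1S)-1-hydroxy-3-methoxy-3-oxopropyl]furan-2-carboxylate
Product: 9 tert-butyl 4-bromo-5-[(1S)-3-methoxy-3-oxo-1-(triethylsilyloxy)propyl]furan-2-carboxylate
Conditions: TESCl, imidazole, CH2Cl2, 0 °C
Reagents that add atoms: chlorotriethylsilane, CC[Si](Cl)(CC)CC
Why: Standard silylation of a secondary alcohol; the TES ether blocks retro-aldol cleavage, should survive the palladium, rhodium and samarium steps, and comes off at the end with buffered fluoride.

Step 5
Reactants: 9 tert-butyl 4-bromo-5-[(1S)-3-methoxy-3-oxo-1-(triethylsilyloxy)propyl]furan-2-carboxylate; 10 methyl acrylate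
Product: 11 tert-butyl 4-[(E)-3-methoxy-3-oxoprop-1-en-1-yl]-5-[(1S)-3-methoxy-3-oxo-1-(triethylsilyloxy)propyl]furan-2-carboxylate
Conditions: Pd(OAc)2 (5 mol %), P(o-tol)3, Et3N, DMF, 90 °C
Reagents that add atoms: none
Why: Mizoroki–Heck reaction: oxidative addition of the electron-poor 3-bromofuran to zerovalent palladium, syn insertion of the acrylate and syn β-hydride elimination should give the (E)-enoate, the amine base being too weak to eliminate the β-silyloxy ester.

Step 6
Reactants: 11 the (E)-β-(furan-3-yl)acrylate; 12 isopropenylboronic acid pinacol ester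
Product: 13 tert-butyl 4-[(3S)-1-methoxy-4-methyl-1-oxopent-4-en-3-yl]-5-[(1S)-3-methoxy-3-oxo-1-(triethylsilyloxy)propyl]furan-2-carboxylate
Conditions: 12 (3 equiv), [Rh(OH)((R)-binap)]2 (3 mol %), K3PO4 (0.5 equiv), dioxane–H2O 10:1, 50 °C
Reagents that add atoms: none
Why: Hayashi–Miyaura reaction (rhodium-catalysed asymmetric conjugate addition of an alkenylboron reagent to an enoate): the alkenylrhodium species should insert the enoate on the face chosen by the BINAP ligand, setting the (S) side-chain centre under catalyst control, and water protonates the rhodium enolate under near-neutral conditions that spare the β-silyloxy ester.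

Step 7
Reactants: 13 the tert-butyl furoate from step 6
Product: 15 4-[(3S)-1-methoxy-4-methyl-1-oxopent-4-en-3-yl]-5-[(1S)-3-methoxy-3-oxo-1-(triethylsilyloxy)propyl]furan-2-carboxylic acid, via trimethylsilyl ester 14 (not isolated)
Conditions: TMSOTf, 2,6-lutidine, CH2Cl2, 0 °C; then pH 5 buffer
Reagents that add atoms: none
Why: Lewis-acid cleavage of a tert-butyl ester (O-silylation, loss of isobutene, hydrolysis of the silyl ester on work-up), with the lutidine buffer excluding protic acid so that the furan, the isopropenyl group, the TES ether and the methyl esters should be untouched.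

Step 8
Reactants: 16 (R)-4-(tert-butyldimethylsilyloxy)cyclopent-2-en-1-one
Product: 17 (1S,4R)-4-(tert-butyldimethylsilyloxy)-1-methylcyclopent-2-en-1-ol
Conditions: MeLi, Et2O, −78 °C; aq. NH4Cl
Reagents that add atoms: methyllithium, [Li]C
Why: 1,2-Addition of the organolithium to the enone carbonyl on the face anti to the bulky silyloxy group should place the new hydroxyl cis to the silyloxy group, so the tertiary carbinol centre is set by the substrate.

Step 9
Reactants: 17 (1S,4R)-4-(tert-butyldimethylsilyloxy)-1-methylcyclopent-2-en-1-ol
Product: 18 (1S,4R)-1-methylcyclopent-2-ene-1,4-diol (cis)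
Conditions: Bu4NF, THF, 0 → 25 °C
Reagents that add atoms: none
Why: Fluoride-mediated desilylation frees the secondary allylic alcohol without affecting either carbinol centre.

Step 10
Reactants: 15 the furoic acid from step 7; 18 (1S,4R)-1-methylcyclopent-2-ene-1,4-diol
Product: 19 (1R,4S)-4-hydroxy-4-methylcyclopent-2-en-1-yl 4-[(3S)-1-methoxy-4-methyl-1-oxopent-4-en-3-yl]-5-[(1S)-3-methoxy-3-oxo-1-(triethylsilyloxy)propyl]furan-2-carboxylate
Conditions: EDC·HCl, DMAP, CH2Cl2, 0 → 25 °C (18 in slight excess)
Reagents that add atoms: none
Why: Steglich esterification: the carbodiimide-activated acid, relayed by DMAP, should acylate only the secondary allylic hydroxyl, the tertiary one being too hindered, which leaves a small free OH on the face that must react next.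

Step 11
Reactants: 19 the cyclopentenyl furoate
Product: 20 lactone-fused 7-oxanorbornene cycloadduct (oxygen bridge between the former furan C2 and C5; γ-lactone from the C2 bridgehead to the exo carbon of the cis,exo-fused cyclopentane)
Conditions: CH2Cl2 (0.05 M, trace BHT), 15 kbar, 25 °C, 48 h; decompress, concentrate at 0 °C, use at once
Reagents that add atoms: none
Why: Proposed new method: a concerted suprafacial [4+2] cycloaddition is proposed in which furan C2 and C5 bond to the two alkene carbons of the cyclopentenyl ester while the furan oxygen stays as the 7-oxa bridge. The closest known reaction type is the intramolecular Diels–Alder reaction of furans joined by three atoms to unactivated alkenes (furfuryl allyl ethers, N-allyl-2-furamides), run thermally or at 10–19 kbar; an ester tether of this kind has not been shown. The six-membered carbocycle is the cycloadduct ring itself (its C=C is the former furan C3=C4), and the γ-lactone closes through the C(=O)–O–CH tether in the exo-tether mode, which requires the less stable s-cis ester rotamer. Both bridgeheads and both new ring-fusion CH centres are set relative to the ester-bearing carbinol carbon, because a three-atom tether reaches only the alkene face syn to the acyloxy group and only with the tether syn to the oxygen bridge. That face and mode are the only selectivity needed and the short tether enforces them, while the reacting face carries the small tertiary OH and not the methyl group. The two alkyl groups on the furan offset the carboxylate and pressure favours the compact transition state and adduct against the expected reversibility, which is why the adduct is kept cold and reduced at once.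

Step 12
Reactants: 20 the cycloadduct
Product: 22 O-triethylsilyl ether of the target, via ring-opened hydroxy diester 21 (not isolated)
Conditions: SmI2 (2.5 equiv), HMPA, tBuOH (2 equiv), THF, −78 → −40 °C; then warm to 25 °C
Reagents that add atoms: none
Why: Samarium diiodide reduction of an α-alkoxy ester: electron transfer to the lactone carbonyl should expel the bridge oxygen (the only C–O bond α to a carbonyl, and also allylic and strained), the dienolate is protonated kinetically at the α-carbon on the face opposite the departed oxygen to give the cis-fused lactone with the C=C unmoved, and the trivalent samarium tertiary alkoxide acylates the nearby methyl ester by 5-exo attack (γ-lactone preferred over the δ-lactone with the other ester); no base equilibration is used, since it could move the double bond into conjugation.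

Step 13
Reactants: 22 O-triethylsilyl ether of the target
Product: 23 target CNP0148106.2
Conditions: HF·pyridine, pyridine, THF, 0 °C
Reagents that add atoms: none
Why: Fluoride-mediated desilylation under pyridine-buffered conditions should remove the TES group without opening either lactone or dehydrating the tertiary alcohol.

Compound list
1 | 4,5-dibromofuran-2-carboxylic acid | OC(=O)c1cc(Br)c(Br)o1 | starting material
2 | tert-butyl 4,5-dibromofuran-2-carboxylate | CC(C)(C)OC(=O)c1cc(Br)c(Br)o1 | intermediate
3 | [3-bromo-5-(tert-butoxycarbonyl)furan-2-yl]magnesium chloride | CC(C)(C)OC(=O)c1cc(Br)c([Mg]Cl)o1 | intermediate (not isolated)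
4 | tert-butyl 4-bromo-5-[(chloromagnesiooxy)(dimethylamino)methyl]furan-2-carboxylate | CN(C)C(O[Mg]Cl)c1oc(C(=O)OC(C)(C)C)cc1Br | intermediate (not isolated)
5 | tert-butyl 4-bromo-5-formylfuran-2-carboxylate | O=Cc1oc(C(=O)OC(C)(C)C)cc1Br | intermediate
6 | 1-methoxy-1-(trimethylsilyloxy)ethene | C=C(OC)O[Si](C)(C)C | starting material
7 | tert-butyl 4-bromo-5-[(1S)-3-methoxy-3-oxo-1-(trimethylsilyloxy)propyl]furan-2-carboxylate | Brc1cc(C(=O)OC(C)(C)C)oc1[C@H](CC(=O)OC)O[Si](C)(C)C | intermediate (not isolated)
8 | tert-butyl 4-bromo-5-[(1S)-1-hydroxy-3-methoxy-3-oxopropyl]furan-2-carboxylate | Brc1cc(C(=O)OC(C)(C)C)oc1[C@H](CC(=O)OC)O | intermediate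
9 | tert-butyl 4-bromo-5-[(1S)-3-methoxy-3-oxo-1-(triethylsilyloxy)propyl]furan-2-carboxylate | Brc1cc(C(=O)OC(C)(C)C)oc1[C@H](CC(=O)OC)O[Si](CC)(CC)CC | intermediate
10 | methyl acrylate | C=CC(=O)OC | starting material
11 | tert-butyl 4-[(E)-3-methoxy-3-oxoprop-1-en-1-yl]-5-[(1S)-3-methoxy-3-oxo-1-(triethylsilyloxy)propyl]furan-2-carboxylate | COC(=O)/C=C/c1cc(C(=O)OC(C)(C)C)oc1[C@H](CC(=O)OC)O[Si](CC)(CC)CC | intermediate
12 | isopropenylboronic acid pinacol ester | C=C(C)B1OC(C)(C)C(C)(C)O1 | starting material
13 | tert-butyl 4-[(3S)-1-methoxy-4-methyl-1-oxopent-4-en-3-yl]-5-[(1S)-3-methoxy-3-oxo-1-(triethylsilyloxy)propyl]furan-2-carboxylate | C=C(C)[C@H](CC(=O)OC)c1cc(C(=O)OC(C)(C)C)oc1[C@H](CC(=O)OC)O[Si](CC)(CC)CC | intermediate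
14 | trimethylsilyl ester of acid 15 | C=C(C)[C@H](CC(=O)OC)c1cc(C(=O)O[Si](C)(C)C)oc1[C@H](CC(=O)OC)O[Si](CC)(CC)CC | intermediate (not isolated)
15 | 4-[(3S)-1-methoxy-4-methyl-1-oxopent-4-en-3-yl]-5-[(1S)-3-methoxy-3-oxo-1-(triethylsilyloxy)propyl]furan-2-carboxylic acid | C=C(C)[C@H](CC(=O)OC)c1cc(C(=O)O)oc1[C@H](CC(=O)OC)O[Si](CC)(CC)CC | intermediate
16 | (R)-4-(tert-butyldimethylsilyloxy)cyclopent-2-en-1-one | CC(C)(C)[Si](C)(C)O[C@@H]1CC(=O)C=C1 | starting material
17 | (1S,4R)-4-(tert-butyldimethylsilyloxy)-1-methylcyclopent-2-en-1-ol (OH and silyloxy cis) | CC(C)(C)[Si](C)(C)O[C@@H]1C[C@](C)(O)C=C1 | intermediate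
18 | (1S,4R)-1-methylcyclopent-2-ene-1,4-diol (cis diol) | O[C@@H]1C[C@](C)(O)C=C1 | intermediate
19 | (1R,4S)-4-hydroxy-4-methylcyclopent-2-en-1-yl 4-[(3S)-1-methoxy-4-methyl-1-oxopent-4-en-3-yl]-5-[(1S)-3-methoxy-3-oxo-1-(triethylsilyloxy)propyl]furan-2-carboxylate | C=C(C)[C@H](CC(=O)OC)c1cc(C(=O)O[C@@H]2C[C@](C)(O)C=C2)oc1[C@H](CC(=O)OC)O[Si](CC)(CC)CC | intermediate
20 | lactone-fused 7-oxanorbornene: oxygen bridge between the former furan C2 and C5; γ-lactone from the C2 bridgehead to the cyclopentane C–O carbon; cyclopentane cis,exo-fused with its lactone oxygen and tertiary OH syn to the bridge and methyl anti; the C5 bridgehead bears (S)-CH(OTES)CH2CO2Me and the neighbouring alkene carbon the (S)-CH(isopropenyl)CH2CO2Me chain | C=C(C)[C@H](CC(=O)OC)C1=C[C@]42C(=O)O[C@@H]3C[C@](C)(O)[C@@H]([C@H]23)[C@]1([C@H](CC(=O)OC)O[Si](CC)(CC)CC)O4 | intermediate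
21 | ring-opened tertiary alcohol (formed as its samarium alkoxide): cyclohexene with cis-fused γ-lactone (α-H anti to the new tertiary OH) and cis-fused cyclopentane, the tertiary carbinol carbon bearing (S)-CH(OTES)CH2CO2Me | C=C(C)[C@H](CC(=O)OC)C1=C[C@@H]2C(=O)O[C@@H]3C[C@](C)(O)[C@@H]([C@H]23)[C@@]1(O)[C@H](CC(=O)OC)O[Si](CC)(CC)CC | intermediate (not isolated)
22 | O-triethylsilyl ether of the target (spiro γ-lactone closed, carbinol silylated) | C=C(C)[C@H](CC(=O)OC)C1=C[C@@H]2C(=O)O[C@@H]3C[C@](C)(O)[C@@H]([C@H]23)[C@]12OC(=O)C[C@@H]2O[Si](CC)(CC)CC | intermediate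
23 | CNP0148106.2: cyclohexene with cis-fused γ-lactone and cis-fused methylcyclopentanol, spiro β-hydroxy-γ-lactone whose ring oxygen is syn to the cyclopentane, and an (S)-CH(isopropenyl)CH2CO2Me chain on the alkene | C=C(C)[C@H](CC(=O)OC)C1=C[C@@H]2C(=O)O[C@@H]3C[C@](C)(O)[C@@H]([C@H]23)[C@]12OC(=O)C[C@@H]2O | target

Total steps: 13. Longest linear sequence: 11 steps (1 → 23 through steps 1–7 and 10–13); the cyclopentene branch (steps 8–9) joins at step 10.

Steps most likely to fail

Step 11 (the step without direct precedent). The ester may not populate the s-cis rotamer, the furoate is electronically poorly matched with an unactivated alkene, the new bond to the alkene carbon beside the quaternary carbinol is crowded, and the adduct may revert on decompression before it can be reduced. The fallback uses known chemistry and changes the tether from an ester to an acetal, so that the substrate belongs to the established class of furfuryl allyl ethers. It sets out from acid 15.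
- Isobutyl chloroformate and N-methylmorpholine (THF, −15 °C) would give the mixed carbonic anhydride F1, which NaBH4 in THF–MeOH should reduce to the 2-(hydroxymethyl)furan F2 without touching the methyl esters.
- MnO2 in CH2Cl2 would give the furfural F3, and MeOSiMe3 with catalytic TMSOTf (CH2Cl2, −78 °C) the dimethyl acetal F4 under aprotic conditions.
- TESOTf and 2,4,6-collidine (CH2Cl2, 0 °C) should exchange one methoxy group for a collidinium leaving group, giving the salt F5. The secondary hydroxyl of diol 18 displaces it to give the mixed methyl cyclopentenyl acetal F6 (both epimers at the acetal carbon, which is oxidised later).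
- Heating F6 in toluene or compressing it to 10–15 kbar should give the acetal-bridged cycloadduct F7 by the same exo-tether addition on the face syn to the tether oxygen.
- PPTS in wet acetone would hydrolyse the methyl lactol ether to the lactol F8, and TEMPO with PhI(OAc)2 (CH2Cl2, 0 °C) would oxidise it to the lactone, coming back to the route at cycloadduct 20.

Step 6. Transmetalation of the α-branched alkenylboronate may be slow and lose out to protodeboronation, the ortho-substituted β-furyl enoate may insert sluggishly, and facial selectivity may be poor if the ligand and the existing carbinol centre are mismatched. The fallback replaces catalyst control by auxiliary control and sets out from bromide 9.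
- Heck coupling under the conditions of step 5 with (R)-3-acryloyl-4-phenyloxazolidin-2-one F9 (made from (R)-4-phenyloxazolidin-2-one, BuLi and acryloyl chloride) would give the N-enoyl imide F10.
- Isopropenylmagnesium bromide with CuBr·SMe2 (THF, −40 °C) should add to the magnesium-chelated s-cis imide on the face away from the phenyl group, which corresponds to the (S) centre, giving the conjugate adduct F11.
- MeMgBr in MeOH (bromomagnesium methoxide, 0 °C) would exchange the auxiliary for methoxide and come back to the route at tert-butyl ester 13.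

Step 12. Cycloreversion may compete with electron transfer, the dienolate may be protonated at the γ-carbon, the silyl group may migrate to the new tertiary alkoxide, the silyloxy group may eliminate, or the alkoxide may acylate the wrong ester. The fallback separates reduction, deprotection and ring closure, and closes the lactone on the free diol under neutral catalysis (thermodynamic control) instead of through the samarium alkoxide.
- The reduction is quenched with AcOH at −78 °C so that the ring-opened hydroxy diester 21 is isolated.
- From 21, HF·pyridine (pyridine, THF, 0 °C) would remove the silyl group to give the diol diester F12.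
- Catalytic Bu2SnO in toluene at 60 °C should close the five-membered spirolactone through the tertiary hydroxyl (favoured over the six-membered alternative with the other ester), coming back to the route at target 23.

Further compounds
F1 | step 11 | isobutyl carbonic mixed anhydride of acid 15 | C=C(C)[C@H](CC(=O)OC)c1cc(C(=O)OC(=O)OCC(C)C)oc1[C@H](CC(=O)OC)O[Si](CC)(CC)CC
F2 | step 11 | methyl (3S)-3-{5-(hydroxymethyl)-2-[(1S)-3-methoxy-3-oxo-1-(triethylsilyloxy)propyl]furan-3-yl}-4-methylpent-4-enoate | C=C(C)[C@H](CC(=O)OC)c1cc(CO)oc1[C@H](CC(=O)OC)O[Si](CC)(CC)CC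
F3 | step 11 | corresponding 5-formylfuran (furfural) | C=C(C)[C@H](CC(=O)OC)c1cc(C=O)oc1[C@H](CC(=O)OC)O[Si](CC)(CC)CC
F4 | step 11 | corresponding 5-(dimethoxymethyl)furan | C=C(C)[C@H](CC(=O)OC)c1cc(C(OC)OC)oc1[C@H](CC(=O)OC)O[Si](CC)(CC)CC
F5 | step 11 | N-[methoxy(furan-2-yl)methyl]-2,4,6-trimethylpyridinium triflate derived from F4 | C=C(C)[C@H](CC(=O)OC)c1cc(C(OC)[n+]2c(C)cc(C)cc2C)oc1[C@H](CC(=O)OC)O[Si](CC)(CC)CC.[O-]S(=O)(=O)C(F)(F)F
F6 | step 11 | mixed methyl (1R,4S)-4-hydroxy-4-methylcyclopent-2-en-1-yl acetal of furfural F3 (both acetal epimers) | C=C(C)[C@H](CC(=O)OC)c1cc(C(OC)O[C@@H]2C[C@](C)(O)C=C2)oc1[C@H](CC(=O)OC)O[Si](CC)(CC)CC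
F7 | step 11 | acetal-bridged 7-oxanorbornene cycloadduct (methyl lactol ether analogue of 20) | C=C(C)[C@H](CC(=O)OC)C1=C[C@]42C(OC)O[C@@H]3C[C@](C)(O)[C@@H]([C@H]23)[C@]1([C@H](CC(=O)OC)O[Si](CC)(CC)CC)O4
F8 | step 11 | lactol analogue of 20 | C=C(C)[C@H](CC(=O)OC)C1=C[C@]42C(O)O[C@@H]3C[C@](C)(O)[C@@H]([C@H]23)[C@]1([C@H](CC(=O)OC)O[Si](CC)(CC)CC)O4
F9 | step 6 | (R)-3-acryloyl-4-phenyloxazolidin-2-one | C=CC(=O)N1[C@H](c2ccccc2)COC1=O
F10 | step 6 | tert-butyl 4-{(E)-3-oxo-3-[(4R)-2-oxo-4-phenyloxazolidin-3-yl]prop-1-en-1-yl}-5-[(1S)-3-methoxy-3-oxo-1-(triethylsilyloxy)propyl]furan-2-carboxylate | O=C(/C=C/c1cc(C(=O)OC(C)(C)C)oc1[C@H](CC(=O)OC)O[Si](CC)(CC)CC)N1[C@H](c2ccccc2)COC1=O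
F11 | step 6 | (3S)-isopropenyl conjugate adduct of F10 (N-acyl oxazolidinone analogue of 13) | C=C(C)[C@H](CC(=O)N1[C@H](c2ccccc2)COC1=O)c1cc(C(=O)OC(C)(C)C)oc1[C@H](CC(=O)OC)O[Si](CC)(CC)CC
F12 | step 12 | desilylated diol diester (21 without the triethylsilyl group) | C=C(C)[C@H](CC(=O)OC)C1=C[C@@H]2C(=O)O[C@@H]3C[C@](C)(O)[C@@H]([C@H]23)[C@@]1(O)[C@H](CC(=O)OC)O
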